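## The problem

The target is an isoflavone: a chromen-4-one (rings A and C) with ring B attached at C3. Ring A is fully substituted (5-OH, 6-prenyl, 7-OH, 8-prenyl), and ring B carries 2'-OMe, 3'-prenyl and 4'-OH next to the biaryl-type C3–C1' bond. There is no stereocenter, so the task is one of regiochemistry. Three prenyl groups must each be placed between two oxygen-bearing carbons, one methyl ether must be told apart from three free phenols, and ring B must end up on C3, not on C2. The prenyl groups are the fragile part. Each lies ortho to a phenol and closes to a 2,2-dimethylchroman under strong protic or Lewis acid, each is attacked by electrophilic halogen and by oxidants, and together they rule out hydrogenolysis. The phloroglucinol ring is easily oxidised once its phenols are free, so the phenols should stay masked until the end by groups that leave under mild acid. The feature that opens the route is the C4 carbonyl: it is a one-carbon bridge between C4a of ring A and the vinylic carbon C3. The 2,4-diprenylphloroglucinol unit has a mirror plane through C4a and C7, so the two oxygens flanking C4a (the later O1 and 5-OH) are equivalent. C4 can therefore be carbon monoxide inserted between a symmetric ring A iodide and an alkenyl nucleophile that carries ring B on C3 and holds C2 as a methoxyvinyl carbon at the formyl oxidation level. The last bond, O1–C2, then closes by addition–elimination.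

## Retrosynthesis

**Target 26 to enone 24 (cut O1–C2, unmask four phenols).** Ring C is opened at the O1–C2 bond, which leads back through the tetraphenol 25 to the MOM-protected β-methoxy enone 24. This cut is preferred over a cut at C3–C1', which would leave ring C to be built separately on the hindered ring A and would require coupling at an aryl carbon flanked by a methoxy group. With 24, the ring closure costs no step: the acid that removes the MOM ethers also lets the freed ortho phenol displace methoxide from C2. The forward reaction must use acid mild enough to spare three prenyl groups that sit next to newly freed phenols.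

**Enone 24 to iodide 9, carbon monoxide 23 and boronate 22 (cut C4a–C4 and C4–C3).** Both bonds to the carbonyl carbon are cut in one operation, giving three components of very unequal size. Against a stepwise acylation of ring A (a Friedel–Crafts or Hoesch reaction on a diprenylphloroglucinol), this cut needs no Lewis acid and attaches ring B, C3 and C2 at once. Iodide 9 is symmetric, so no regiochemical question arises. The forward reaction must insert carbon monoxide before the alkenyl group is transferred; the two ortho MOM ethers of 9 slow direct coupling and so help.

**Iodide 9 to phloroglucinol 1 and prenyl bromide 3 (cut C–I and two aryl–prenyl bonds).** Every ring carbon of tris-MOM ether 2 lies between two MOM ethers. Three successive ortho-lithiations (2 to 5, 5 to 7, 7 to 9) therefore place two prenyl groups and the iodine without any isomer problem. Direct C-prenylation of free phloroglucinol gives mixtures of C- and O-alkylated and over-alkylated products, so it is not used. The forward reactions must metalate the ring and not the benzylic, allylic CH2 of the prenyl groups already present.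

**Boronate 22 to enol triflate 21 and ketone 19 (cut C–B, then O–Tf).** The alkenyl C–B bond is traced to the enol triflate 21 of the α-methoxy ketone 19. Ketone 19 has a single enolisable position, and its enolate is formed with defined geometry. A route through bromination and elimination of an enol ether was set aside: electrophilic bromine would not reliably distinguish the enol ether from the prenyl alkene and the activated ring B. The forward reactions are O-triflation and Miyaura borylation with retention.

**Ketone 19 to aldehyde 15 and stannane 16 (cut the bond between the later C3 and C2).** The methoxymethyl carbon, which becomes C2 of the isoflavone, is added as methoxymethyllithium 17 to aldehyde 15. Oxidation of alcohol 18 then gives 19. This brings C2 in at the correct oxidation level with its methoxy group already attached.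

**Aldehyde 15 to 4-hydroxy-2-methoxybenzaldehyde 10 and prenyl bromide 3 (cut C3'–prenyl).** The position between the methoxy group and the MOM ether of 11 is the most acidic ring position. With the aldehyde masked in the flask as an α-amino alkoxide, lithiation and prenylation at that carbon give 15. The starting aldehyde 10 already holds the methyl ether and the free phenol on the correct oxygens, so no differentiation step is needed.

## Roads not taken

**Alternative 1:** The cut is at C3–C1', made in the forward sense by a 1,2-aryl shift. The 2'-hydroxychalcone A2 (from a Claisen–Schmidt condensation) is treated with Tl(NO3)3 in methanol and trimethyl orthoformate. Ring B migrates to the α-carbon, and acid closes O1–C2 to the tribromo isoflavone A1.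
- Merits: the rearrangement follows the biosynthesis and is among the most reliable isoflavone constructions. The chalcone comes from two simple aromatic halves, and the bromine atoms stand in for prenyl groups that would not survive the oxidant.
- Weak points for this target: a stoichiometric trivalent thallium salt is needed. All three prenyl groups must then be introduced by a threefold cross-coupling at C–Br bonds that each lie between two oxygen-bearing carbons. Prenyl–metal reagents tend to give linear and branched isomers, and incomplete coupling gives mixtures that are hard to separate. Finally, three benzyl ethers must be removed beside three prenyl alkenes. That excludes hydrogenolysis and leaves Lewis acids, which promote chroman formation.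
- Comparison: the key step of this road is better precedented than a carbonylative coupling with a β-alkoxyalkenylboronate, and in that respect it is the safer plan. The chosen plan sets against this that all prenyl groups are placed early by directed lithiation with no isomer problem, that the two halves are joined convergently, and that the end game is one mild acid step. The chosen plan does use a stoichiometric tin reagent in step 7.

**Alternative 2:** The cut is inside ring A: C8–C8a, C6–C7 and C4a–C8a. Heating the cyclobutenone A4 with the siloxyalkyne A5 (Danheiser benzannulation through a vinylketene) gives the phenol A3, a 2,4-diprenylphloroglucinol with three different oxygen substituents and C4a unsubstituted.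
- Merits: the regiochemistry is built in, both prenyl groups arrive with the components, and no lithiation is run next to a prenyl group. The free phenol could direct a later acylation to C4a.
- Weak points: ring A is symmetric about the C4a–C7 axis, so the differentiation of the three oxygens buys nothing here. A4 and A5 each need several steps, whereas phloroglucinol gives the same substitution pattern in three operations. The step also leaves the main problem open, since C4, C3, C2 and ring B must still be attached to a hindered, acid-sensitive arene.
- Comparison: this road is better in one respect: it avoids the repeated lithiations of steps 2 to 4 and their risk of lateral metalation. The chosen plan sets against this a cheap symmetric starting material, a much shorter ring A sequence, and a key step that also builds the carbonyl bridge.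

**Alternative 3:** The cut is inside ring B: C3'–C4', C1'–C2' and C4'–C5'. The chromon-3-yl cyclobutenone A7 is heated with the alkynyl ether A8. The benzannulation gives the isoflavone A6 with 2'-OMe, 3'-prenyl and a free 4'-OH, leaving two MOM ethers to remove.
- Merits: this is the most convergent late stage of all the plans. The substitution pattern of ring B follows from the mechanism, and the 4'-phenol needs no protecting group.
- Weak points: A7 is a strained enone attached to a chromone that is itself a Michael acceptor, and it must first be made from a functionalised chromone. Ring A must be prepared just as in the chosen route, and ring C must be built and functionalised at C3 in addition. A8 is a sensitive ynol ether that must be prepared. The thermal cascade runs through ketene intermediates in a molecule with two prenyl alkenes.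
- Comparison: in late-stage convergence and in the regiochemical certainty of ring B, this road is better than the lithiation of step 6. The chosen plan sets against this that ring B is bought as a simple benzaldehyde, that every component is made by standard aromatic chemistry, and that the total is shorter because no separate chromone synthesis is needed.

Key step: step 11

Remark on the chemistry: enone 24 is drawn as the (Z)-isomer (methoxy cis to the aroyl group), which follows from retention of geometry from 21 through 22. Both geometrical isomers converge on 26 in step 12, so this geometry has no consequence.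

## Route

**Step 1**
Reactants: 1 phloroglucinol
Product: 2 1,3,5-tris(methoxymethoxy)benzene
Conditions: NaH, MOMCl, DMF, 0 °C to rt
Reagents that add atoms: chloromethyl methyl ether, COCCl
Why: Williamson-type O-alkylation of the tris-phenoxide; the hard chloromethyl ether alkylates on oxygen, not on carbon.

**Step 2**
Reactants: 2 1,3,5-tris(methoxymethoxy)benzene; 3 prenyl bromide (1-bromo-3-methylbut-2-ene)
Product: 5 1,3,5-tris(methoxymethoxy)-2-(3-methylbut-2-enyl)benzene, via aryllithium 4 (not isolated)
Conditions: n-BuLi, TMEDA, THF, 0 °C; then CuI (10 mol %), 3, −78 °C to rt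
Reagents that add atoms: none
Why: Directed ortho-metalation at a ring carbon flanked by two MOM ethers, then copper-catalysed alkylation of the aryl anion at the primary carbon of the allylic bromide; all three ring positions of 2 are equivalent.

**Step 3**
Reactants: 5 1,3,5-tris(methoxymethoxy)-2-(3-methylbut-2-enyl)benzene; 3 prenyl bromide
Product: 7 1,3,5-tris(methoxymethoxy)-2,4-bis(3-methylbut-2-enyl)benzene, via aryllithium 6 (not isolated)
Conditions: n-BuLi, TMEDA, THF, 0 °C; then CuI (10 mol %), 3, −78 °C to rt
Reagents that add atoms: none
Why: Second directed ortho-metalation and alkylation; the two remaining ring hydrogens of 5 are equivalent and each lies between two MOM ethers, whose coordination favours ring lithiation over lateral deprotonation.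

**Step 4**
Reactants: 7 1,3,5-tris(methoxymethoxy)-2,4-bis(3-methylbut-2-enyl)benzene
Product: 9 2-iodo-1,3,5-tris(methoxymethoxy)-4,6-bis(3-methylbut-2-enyl)benzene, via aryllithium 8 (not isolated)
Conditions: n-BuLi, TMEDA, THF, 0 °C; then ICH2CH2I, −78 °C to rt
Reagents that add atoms: 1,2-diiodoethane, ICCI
Why: Directed ortho-metalation of the last ring C–H, then iodination of the aryllithium; 1,2-diiodoethane delivers iodine without free I2 that could add to the prenyl alkenes.

**Step 5**
Reactants: 10 4-hydroxy-2-methoxybenzaldehyde
Product: 11 2-methoxy-4-(methoxymethoxy)benzaldehyde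
Conditions: MOMCl, K2CO3, acetone, rt
Reagents that add atoms: chloromethyl methyl ether, COCCl
Why: O-alkylation of the single, acidic para-formyl phenol under mild base; the aldehyde is untouched.

**Step 6**
Reactants: 11 2-methoxy-4-(methoxymethoxy)benzaldehyde; 3 prenyl bromide
Product: 15 2-methoxy-4-(methoxymethoxy)-3-(3-methylbut-2-enyl)benzaldehyde, via lithium α-amino alkoxide 12 (not isolated), via ring-lithiated amino alkoxide 13 (not isolated), via prenylated amino alkoxide 14 (not isolated)
Conditions: 1-methylpiperazine, n-BuLi, THF, −20 °C; 11; then n-BuLi (3 equiv), TMEDA, −20 °C; CuI (10 mol %), 3 (excess), −78 °C to rt; aq. work-up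
Reagents that add atoms: none
Why: Directed ortho-metalation with the aldehyde protected in the flask as its α-amino alkoxide; the piperazine-derived alkoxide is a weak director, so lithiation goes to the carbon between the methoxy group and the MOM ether, and aqueous work-up releases the aldehyde.

**Step 7**
Reactants: 15 2-methoxy-4-(methoxymethoxy)-3-(3-methylbut-2-enyl)benzaldehyde; 16 tributyl(methoxymethyl)stannane
Product: 18 2-methoxy-1-[2-methoxy-4-(methoxymethoxy)-3-(3-methylbut-2-enyl)phenyl]ethanol (racemic), via methoxymethyllithium 17 (not isolated)
Conditions: 16, n-BuLi, THF, −78 °C; then 15, −78 °C; aq. work-up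
Reagents that add atoms: none
Why: Tin–lithium exchange gives the α-alkoxy organolithium, which adds 1,2 to the aldehyde; the new carbinol center is racemic and is removed in step 8.

**Step 8**
Reactants: 18 2-methoxy-1-[2-methoxy-4-(methoxymethoxy)-3-(3-methylbut-2-enyl)phenyl]ethanol
Product: 19 2-methoxy-1-[2-methoxy-4-(methoxymethoxy)-3-(3-methylbut-2-enyl)phenyl]ethanone
Conditions: Dess–Martin periodinane, NaHCO3, CH2Cl2, 0 °C to rt
Reagents that add atoms: none
Why: Dess–Martin oxidation of a benzylic secondary alcohol; the buffered, non-acidic conditions leave the MOM ether and the prenyl alkene intact.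

**Step 9**
Reactants: 19 2-methoxy-1-[2-methoxy-4-(methoxymethoxy)-3-(3-methylbut-2-enyl)phenyl]ethanone
Product: 21 (Z)-2-methoxy-1-[2-methoxy-4-(methoxymethoxy)-3-(3-methylbut-2-enyl)phenyl]ethenyl trifluoromethanesulfonate, via potassium enolate 20 (not isolated)
Conditions: KN(SiMe3)2, THF, −78 °C; then PhNTf2, −78 to 0 °C
Reagents that add atoms: N-phenylbis(trifluoromethanesulfonimide), O=S(=O)(N(c1ccccc1)S(=O)(=O)C(F)(F)F)C(F)(F)F
Why: Enolate O-triflation; the ketone has one enolisable position, and the (Z)-enolate (enolate oxygen cis to the methoxy group) is favoured by chelation and by the twisted ortho-substituted aryl group, which fixes the triflate geometry.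

**Step 10**
Reactants: 21 (Z)-2-methoxy-1-[2-methoxy-4-(methoxymethoxy)-3-(3-methylbut-2-enyl)phenyl]ethenyl trifluoromethanesulfonate
Product: 22 2-[(E)-2-methoxy-1-[2-methoxy-4-(methoxymethoxy)-3-(3-methylbut-2-enyl)phenyl]ethenyl]-4,4,5,5-tetramethyl-1,3,2-dioxaborolane
Conditions: B2pin2, PdCl2(PPh3)2 (3 mol %), PPh3 (6 mol %), KOPh, toluene, 50 °C
Reagents that add atoms: bis(pinacolato)diboron, CC1(C)OB(OC1(C)C)B1OC(C)(C)C(C)(C)O1
Why: Miyaura borylation of an alkenyl triflate with retention of geometry; the weak base KOPh suppresses Suzuki-type dimerisation of product with triflate, and boron takes the place of the triflate cis to the methoxy group.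

**Step 11**
Reactants: 9 2-iodo-1,3,5-tris(methoxymethoxy)-4,6-bis(3-methylbut-2-enyl)benzene; 23 carbon monoxide; 22 2-[(E)-2-methoxy-1-[2-methoxy-4-(methoxymethoxy)-3-(3-methylbut-2-enyl)phenyl]ethenyl]-4,4,5,5-tetramethyl-1,3,2-dioxaborolane
Product: 24 (Z)-3-methoxy-2-[2-methoxy-4-(methoxymethoxy)-3-(3-methylbut-2-enyl)phenyl]-1-[2,4,6-tris(methoxymethoxy)-3,5-bis(3-methylbut-2-enyl)phenyl]prop-2-en-1-one
Conditions: Pd(OAc)2 (5 mol %), di(1-adamantyl)-n-butylphosphine (10 mol %), Cs2CO3, CO (5 bar), toluene/H2O 20:1, 90 °C
Reagents that add atoms: none
Why: Zerovalent palladium, formed from Pd(OAc)2 and the bulky electron-rich phosphine, inserts into the C4a–I bond of 9. The resulting aryl–palladium is flanked by two MOM ethers and transmetalates slowly, so it first takes up carbon monoxide; migration of the electron-rich aryl group gives the aroyl–palladium species and relieves steric strain. The base-activated boronate 22 then transfers its alkenyl group with retention, and reductive elimination forms C4–C3, so that C4a–C4 and C4–C3 are made in one operation. The closest known reactions are the carbonylative Suzuki–Miyaura ketone synthesis from di-ortho-substituted aryl iodides and the carbonylative coupling of aryl iodides with alkenylboron reagents to aryl vinyl ketones. No ring is closed and no stereocenter is formed; the alkene geometry is carried over from 22 and does not matter later. The selectivity required is carbonylative over direct coupling, and it is secured by the two ortho substituents of 9 and by the carbon monoxide pressure. The symmetry of 9 removes any question of which flanking oxygen becomes O1. The MOM ethers and prenyl groups are inert to the basic, non-oxidising medium.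

**Step 12**
Reactants: 24 (Z)-3-methoxy-2-[2-methoxy-4-(methoxymethoxy)-3-(3-methylbut-2-enyl)phenyl]-1-[2,4,6-tris(methoxymethoxy)-3,5-bis(3-methylbut-2-enyl)phenyl]prop-2-en-1-one
Product: 26 5,7-dihydroxy-3-[4-hydroxy-2-methoxy-3-(3-methylbut-2-enyl)phenyl]-6,8-bis(3-methylbut-2-enyl)chromen-4-one (the target), via tetraphenol enone 25 (not isolated)
Conditions: HCl (ca. 1 M) in MeOH, 40 °C
Reagents that add atoms: none
Why: Acid-catalysed acetal exchange removes the four MOM ethers as dimethoxymethane; a freed ortho phenol of 25 then adds to C2 of the protonated β-methoxy enone and methanol is lost (6-endo addition–elimination), the same closure as in the acid cyclisation of 2-hydroxydeoxybenzoin formyl equivalents; the two ortho phenols are equivalent, and the remaining one becomes the hydrogen-bonded 5-OH.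

## Compound list

1 | phloroglucinol (benzene-1,3,5-triol) | Oc1cc(O)cc(O)c1 | starting material
2 | 1,3,5-tris(methoxymethoxy)benzene | COCOc1cc(OCOC)cc(OCOC)c1 | intermediate
3 | prenyl bromide (1-bromo-3-methylbut-2-ene) | CC(C)=CCBr | starting material
4 | 2-lithio-1,3,5-tris(methoxymethoxy)benzene | [Li]c1c(OCOC)cc(OCOC)cc1OCOC | intermediate (not isolated)
5 | 1,3,5-tris(methoxymethoxy)-2-(3-methylbut-2-enyl)benzene | COCOc1cc(OCOC)c(CC=C(C)C)c(OCOC)c1 | intermediate
6 | 4-lithio-1,3,5-tris(methoxymethoxy)-2-(3-methylbut-2-enyl)benzene | [Li]c1c(OCOC)cc(OCOC)c(CC=C(C)C)c1OCOC | intermediate (not isolated)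
7 | 1,3,5-tris(methoxymethoxy)-2,4-bis(3-methylbut-2-enyl)benzene | COCOc1cc(OCOC)c(CC=C(C)C)c(OCOC)c1CC=C(C)C | intermediate
8 | 6-lithio-1,3,5-tris(methoxymethoxy)-2,4-bis(3-methylbut-2-enyl)benzene | [Li]c1c(OCOC)c(CC=C(C)C)c(OCOC)c(CC=C(C)C)c1OCOC | intermediate (not isolated)
9 | 2-iodo-1,3,5-tris(methoxymethoxy)-4,6-bis(3-methylbut-2-enyl)benzene | Ic1c(OCOC)c(CC=C(C)C)c(OCOC)c(CC=C(C)C)c1OCOC | intermediate
10 | 4-hydroxy-2-methoxybenzaldehyde | O=Cc1ccc(O)cc1OC | starting material
11 | 2-methoxy-4-(methoxymethoxy)benzaldehyde | O=Cc1ccc(OCOC)cc1OC | intermediate
12 | lithium [2-methoxy-4-(methoxymethoxy)phenyl](4-methylpiperazin-1-yl)methanolate (racemic) | [Li]OC(N1CCN(C)CC1)c1ccc(OCOC)cc1OC | intermediate (not isolated)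
13 | lithium [3-lithio-2-methoxy-4-(methoxymethoxy)phenyl](4-methylpiperazin-1-yl)methanolate (racemic) | [Li]OC(N1CCN(C)CC1)c1ccc(OCOC)c([Li])c1OC | intermediate (not isolated)
14 | lithium [2-methoxy-4-(methoxymethoxy)-3-(3-methylbut-2-enyl)phenyl](4-methylpiperazin-1-yl)methanolate (racemic) | [Li]OC(N1CCN(C)CC1)c1ccc(OCOC)c(CC=C(C)C)c1OC | intermediate (not isolated)
15 | 2-methoxy-4-(methoxymethoxy)-3-(3-methylbut-2-enyl)benzaldehyde | O=Cc1ccc(OCOC)c(CC=C(C)C)c1OC | intermediate
16 | tributyl(methoxymethyl)stannane | CCCC[Sn](CCCC)(CCCC)COC | starting material
17 | methoxymethyllithium | [Li]COC | intermediate (not isolated)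
18 | 2-methoxy-1-[2-methoxy-4-(methoxymethoxy)-3-(3-methylbut-2-enyl)phenyl]ethanol (racemic) | COCC(O)c1ccc(OCOC)c(CC=C(C)C)c1OC | intermediate
19 | 2-methoxy-1-[2-methoxy-4-(methoxymethoxy)-3-(3-methylbut-2-enyl)phenyl]ethanone | COCC(=O)c1ccc(OCOC)c(CC=C(C)C)c1OC | intermediate
20 | potassium (Z)-2-methoxy-1-[2-methoxy-4-(methoxymethoxy)-3-(3-methylbut-2-enyl)phenyl]ethenolate | CO/C=C(\O[K])c1ccc(OCOC)c(CC=C(C)C)c1OC | intermediate (not isolated)
21 | (Z)-2-methoxy-1-[2-methoxy-4-(methoxymethoxy)-3-(3-methylbut-2-enyl)phenyl]ethenyl trifluoromethanesulfonate | CO/C=C(\OS(=O)(=O)C(F)(F)F)c1ccc(OCOC)c(CC=C(C)C)c1OC | intermediate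
22 | 2-[(E)-2-methoxy-1-[2-methoxy-4-(methoxymethoxy)-3-(3-methylbut-2-enyl)phenyl]ethenyl]-4,4,5,5-tetramethyl-1,3,2-dioxaborolane | CO/C=C(\B1OC(C)(C)C(C)(C)O1)c1ccc(OCOC)c(CC=C(C)C)c1OC | intermediate
23 | carbon monoxide | [C-]#[O+] | starting material
24 | (Z)-3-methoxy-2-[2-methoxy-4-(methoxymethoxy)-3-(3-methylbut-2-enyl)phenyl]-1-[2,4,6-tris(methoxymethoxy)-3,5-bis(3-methylbut-2-enyl)phenyl]prop-2-en-1-one | CO/C=C(\C(=O)c1c(OCOC)c(CC=C(C)C)c(OCOC)c(CC=C(C)C)c1OCOC)c1ccc(OCOC)c(CC=C(C)C)c1OC | intermediate
25 | (Z)-2-[4-hydroxy-2-methoxy-3-(3-methylbut-2-enyl)phenyl]-3-methoxy-1-[2,4,6-trihydroxy-3,5-bis(3-methylbut-2-enyl)phenyl]prop-2-en-1-one | CO/C=C(\C(=O)c1c(O)c(CC=C(C)C)c(O)c(CC=C(C)C)c1O)c1ccc(O)c(CC=C(C)C)c1OC | intermediate (not isolated)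
26 | 5,7-dihydroxy-3-[4-hydroxy-2-methoxy-3-(3-methylbut-2-enyl)phenyl]-6,8-bis(3-methylbut-2-enyl)chromen-4-one | COc1c(-c2coc3c(CC=C(C)C)c(O)c(CC=C(C)C)c(O)c3c2=O)ccc(O)c1CC=C(C)C | target

## Step count and risks

Total: 12 steps. Longest linear sequence: 8 steps (steps 5 to 12). The ring A branch (steps 1 to 4) joins at step 11.

**Step 11 (key step).** The most likely failure is slow transfer of the bulky, electron-rich alkenyl group to the hindered aroyl–palladium species. Protodeboronation of 22, or capture of the aroyl–palladium by water or carbonate to give the benzoic acid, would then take over. Partial hydrolysis of the vinylogous ester of 24 by the aqueous base is also possible but harmless, because the hydroxymethylene ketone closes in step 12 in the same way. The fallback replaces the carbonylative coupling by an addition and oxidation sequence and sets out from 7 and 21. Compound 7 is lithiated as in step 4 and quenched with DMF to give 2,4,6-tris(methoxymethoxy)-3,5-bis(3-methylbut-2-enyl)benzaldehyde F1. A Nozaki–Hiyama–Kishi coupling of F1 with enol triflate 21 (CrCl2 in excess, NiCl2 catalytic, DMF, rt) gives the allylic alcohol (Z)-3-methoxy-2-[2-methoxy-4-(methoxymethoxy)-3-(3-methylbut-2-enyl)phenyl]-1-[2,4,6-tris(methoxymethoxy)-3,5-bis(3-methylbut-2-enyl)phenyl]prop-2-en-1-ol F2. Dess–Martin oxidation of F2 returns to the route at 24.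

**Step 6.** Lithiation may be incomplete or may go to C5 or C6, and butyllithium may attack the aminal carbon, because the transient amino alkoxide is both a weak protecting group and a weak director. The fallback sets out from 11 and uses an isolated acetal. Compound 11 is treated with 1,2-bis(trimethylsilyloxy)ethane and catalytic Me3SiOTf (CH2Cl2, −78 °C) to give 2-[2-methoxy-4-(methoxymethoxy)phenyl]-1,3-dioxolane F3. Lithiation of F3 (n-BuLi, TMEDA, THF, 0 °C) between the two oxygen substituents and CuI-catalysed alkylation with 3 give 2-[2-methoxy-4-(methoxymethoxy)-3-(3-methylbut-2-enyl)phenyl]-1,3-dioxolane F4. Mild hydrolysis (pyridinium p-toluenesulfonate, wet acetone, rt), which the aryl MOM ether should survive, returns to the route at 15.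

**Step 4 (and, to a lesser degree, steps 2 and 3).** Lateral deprotonation of the benzylic, allylic CH2 groups may compete with ring lithiation at the most crowded stage, and the aryllithium may be quenched incompletely. The fallback sets out from 7 and changes the mechanism to electrophilic aromatic substitution: N-iodosuccinimide in MeCN at 0 °C without acid. The remaining ring carbon is activated by three alkoxy groups and should be iodinated faster than the prenyl alkenes, whose reversible iodonium formation has no internal nucleophile to trap it. The fallback returns to the route at 9 and makes no compound outside the list (F0).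

**Step 10.** Oxidative addition to the electron-rich enol triflate may be slow, so that reduction of the triflate or coupling of product with unreacted triflate competes, and the C–B bond of 22 may be protonolysed on isolation. The fallback sets out from 21 and changes the nucleophile to tin. Stannylation of 21 with (Me3Sn)2 (Pd(PPh3)4, LiCl, THF, 60 °C) gives [(Z)-2-methoxy-1-[2-methoxy-4-(methoxymethoxy)-3-(3-methylbut-2-enyl)phenyl]ethenyl]trimethylstannane F5. A carbonylative Stille coupling of F5 with 9 and carbon monoxide 23 (PdCl2(PPh3)2, CO, toluene, 90 °C) forms the same two bonds and returns to the route at 24.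

**Step 12.** Protonation of a prenyl alkene may lead to chroman formation with the neighbouring free phenol, or to addition of methanol, before all four MOM ethers have been cleaved. The fallback sets out from 24 and avoids Brønsted acid. ZnBr2 and n-PrSH in CH2Cl2 at 0 °C cleave the MOM ethers by soft nucleophilic attack to give tetraphenol 25, which is isolated here. K2CO3 in MeOH at rt then closes ring C by phenoxide addition–elimination, returning to the route at 26. No compound outside the list is made (F0).

## Further compounds

F1 | step 11 | 2,4,6-tris(methoxymethoxy)-3,5-bis(3-methylbut-2-enyl)benzaldehyde | O=Cc1c(OCOC)c(CC=C(C)C)c(OCOC)c(CC=C(C)C)c1OCOC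
F2 | step 11 | (Z)-3-methoxy-2-[2-methoxy-4-(methoxymethoxy)-3-(3-methylbut-2-enyl)phenyl]-1-[2,4,6-tris(methoxymethoxy)-3,5-bis(3-methylbut-2-enyl)phenyl]prop-2-en-1-ol (racemic) | CO/C=C(\C(O)c1c(OCOC)c(CC=C(C)C)c(OCOC)c(CC=C(C)C)c1OCOC)c1ccc(OCOC)c(CC=C(C)C)c1OC
F3 | step 6 | 2-[2-methoxy-4-(methoxymethoxy)phenyl]-1,3-dioxolane | COCOc1ccc(C2OCCO2)c(OC)c1
F4 | step 6 | 2-[2-methoxy-4-(methoxymethoxy)-3-(3-methylbut-2-enyl)phenyl]-1,3-dioxolane | COCOc1ccc(C2OCCO2)c(OC)c1CC=C(C)C
F0 | step 4 | none | none
F5 | step 10 | [(Z)-2-methoxy-1-[2-methoxy-4-(methoxymethoxy)-3-(3-methylbut-2-enyl)phenyl]ethenyl]trimethylstannane | CO/C=C(\[Sn](C)(C)C)c1ccc(OCOC)c(CC=C(C)C)c1OC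
F0 | step 12 | none | none
A1 | alternative 1 | 5,7-bis(benzyloxy)-3-(4-benzyloxy-3-bromo-2-methoxyphenyl)-6,8-dibromochromen-4-one | COc1c(-c2coc3c(Br)c(OCc4ccccc4)c(Br)c(OCc4ccccc4)c3c2=O)ccc(OCc2ccccc2)c1Br
A2 | alternative 1 | (E)-1-[4,6-bis(benzyloxy)-3,5-dibromo-2-hydroxyphenyl]-3-(4-benzyloxy-3-bromo-2-methoxyphenyl)prop-2-en-1-one | COc1c(/C=C/C(=O)c2c(O)c(Br)c(OCc3ccccc3)c(Br)c2OCc2ccccc2)ccc(OCc2ccccc2)c1Br
A3 | alternative 2 | 3-(methoxymethoxy)-2,4-bis(3-methylbut-2-enyl)-5-(triisopropylsilyloxy)phenol | Oc1cc(OCOC)c(CC=C(C)C)c(O[Si](C(C)C)(C(C)C)C(C)C)c1CC=C(C)C
A4 | alternative 2 | 3-(methoxymethoxy)-2-(3-methylbut-2-enyl)cyclobut-2-en-1-one | O=C1CC(OCOC)=C1CC=C(C)C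
A5 | alternative 2 | triisopropyl[(5-methylhex-4-en-1-yn-1-yl)oxy]silane | CC(C)=CCC#CO[Si](C(C)C)(C(C)C)C(C)C
A6 | alternative 3 | 3-[4-hydroxy-2-methoxy-3-(3-methylbut-2-enyl)phenyl]-5,7-bis(methoxymethoxy)-6,8-bis(3-methylbut-2-enyl)chromen-4-one | COc1c(-c2coc3c(CC=C(C)C)c(OCOC)c(CC=C(C)C)c(OCOC)c3c2=O)ccc(O)c1CC=C(C)C
A7 | alternative 3 | 5,7-bis(methoxymethoxy)-6,8-bis(3-methylbut-2-enyl)-3-(4-oxocyclobut-1-en-1-yl)chromen-4-one | O=C1CC=C1c1coc2c(CC=C(C)C)c(OCOC)c(CC=C(C)C)c(OCOC)c2c1=O
A8 | alternative 3 | 1-methoxy-5-methylhex-4-en-1-yne | COC#CCC=C(C)C
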